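**Plan**

- Retrosynthesis: the four benzyl ethers and the two benzyl carbonates on ring B come off last. Ring C is cut at O1–C2, giving a C8a phenol tethered to a (2S,3R)-cis-epoxide. The epoxide goes back to a Z-alkene and an alkyne, cut at C2–C1' (ring B bromide) and, by one-carbon homologation, to a C4a allyl group. The C8–CH2 bond is cut to a ring A phenol and a ring D aldehyde, and ring D at its aryl–acyl bond.
- Forward: ring D aldehyde from methylphloroglucinol (steps 1–4); ring A allylphenol by Claisen rearrangement (steps 5–6); union of rings A and D through the CH2 bridge (step 7); allyl converted into the Z-propenyl chain bearing ring B (steps 8–13); epoxidation and desilylation (steps 14–15); closure of ring C (step 16); global hydrogenolysis (step 17).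
- Enabling feature: on ring C (O1, C2, C3, C4) the catechol ring B at C2 and the C3 hydroxyl lie on the same face, and O1 is bonded to C8a of ring A, whose neighbours C4a and C8 carry C4 and the CH2 link to ring D. A C8a phenol tied through C4a–C4 to a cis-epoxide can therefore reach C2 from the rear and leave exactly this relationship.
- Stereochemistry: the acyl stereocentre is bought with (S)-2-methylbutanoic acid. C3 (R) and a provisional C2 (S) come from the (S,S)-Mn(salen)Cl-catalysed epoxidation of the Z-alkene. C2 becomes R by inversion in the ring closure.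

Key step: step 16

Remark: flavan numbering (O1, C2, C3, C4, C4a, C5–C8, C8a) is used for these atoms in all intermediates; ArD = 2,6-bis(benzyloxy)-4-methoxy-3-methyl-5-[(2S)-2-methylbutanoyl]phenyl (ring D); salen = N,N'-bis(3,5-di-tert-butylsalicylidene)cyclohexane-1,2-diaminate; compounds 1, 2, 9 and 18 are taken as catalogue materials.

Step 1
Reactants: 1 (S)-2-methylbutanoic acid; 2 2,4,6-trihydroxytoluene
Product: 4 (2S)-2-methyl-1-(2,4,6-trihydroxy-3-methylphenyl)butan-1-one, via (S)-2-methylbutanoyl chloride 3 (not isolated)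
Conditions: (COCl)2, DMF (cat.), CH2Cl2, 0 °C to rt; then 2, AlCl3, PhNO2/CH2Cl2, 0 °C to rt
Reagents that add atoms: none
Why: Friedel–Crafts acylation of the electron-rich phloroglucinol ring at one of its two equivalent free carbons; the stereocentre is carried in from 1, and the low temperature should keep enolisation of the acyl chloride or of the aluminium-bound ketone (racemisation) slow.

Step 2
Reactants: 4 (2S)-2-methyl-1-(2,4,6-trihydroxy-3-methylphenyl)butan-1-one
Product: 5 (2S)-1-[4,6-bis(benzyloxy)-2-hydroxy-3-methylphenyl]-2-methylbutan-1-one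
Conditions: BnBr (2.1 equiv), K2CO3, acetone, reflux
Reagents that add atoms: benzyl bromide, BrCc1ccccc1
Why: Williamson etherification in which the non-chelated para hydroxyl reacts first and, of the two carbonyl-chelated ortho hydroxyls, the one flanked only by a ring hydrogen is benzylated, while the one wedged between the C-methyl group and the ketone should stay hydrogen-bonded and free.

Step 3
Reactants: 5 (2S)-1-[4,6-bis(benzyloxy)-2-hydroxy-3-methylphenyl]-2-methylbutan-1-one
Product: 6 (2S)-1-[4,6-bis(benzyloxy)-2-methoxy-3-methylphenyl]-2-methylbutan-1-one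
Conditions: MeI, K2CO3, DMF, 40 °C
Reagents that add atoms: iodomethane, CI
Why: Williamson O-methylation of the remaining hindered, chelated phenol with a small electrophile in a dipolar solvent, which fixes the methoxy group between the acyl and C-methyl groups as in ring D of the target.

Step 4
Reactants: 6 (2S)-1-[4,6-bis(benzyloxy)-2-methoxy-3-methylphenyl]-2-methylbutan-1-one
Product: 8 2,6-bis(benzyloxy)-4-methoxy-3-methyl-5-[(2S)-2-methylbutanoyl]benzaldehyde (ArD-CHO), via aryl iminium dichlorophosphate 7 (not isolated)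
Conditions: POCl3, DMF, 0 to 50 °C; then aq. NaOAc
Reagents that add atoms: N,N-dimethylformamide, CN(C)C=O (formyl carbon); water, O (formyl oxygen on hydrolysis)
Why: Vilsmeier–Haack formylation at the only unsubstituted ring carbon, which is ortho to both benzyloxy groups and para to the methoxy group and so remains nucleophilic despite the twisted, meta-placed ketone.

Step 5
Reactants: 9 3,5-bis(benzyloxy)phenol
Product: 10 1-(allyloxy)-3,5-bis(benzyloxy)benzene
Conditions: allyl bromide, K2CO3, acetone, reflux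
Reagents that add atoms: allyl bromide, C=CCBr
Why: Williamson etherification of the single free phenol with an unhindered allylic halide.

Step 6
Reactants: 10 1-(allyloxy)-3,5-bis(benzyloxy)benzene
Product: 11 2-allyl-3,5-bis(benzyloxy)phenol
Conditions: PhNEt2, 190 °C
Reagents that add atoms: none
Why: Aromatic Claisen rearrangement, a [3,3]-sigmatropic shift of the allyl group to one of the two equivalent ortho carbons followed by tautomerisation, which places C4 on the future C4a next to the phenol oxygen.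

Step 7
Reactants: 8 2,6-bis(benzyloxy)-4-methoxy-3-methyl-5-[(2S)-2-methylbutanoyl]benzaldehyde; 11 2-allyl-3,5-bis(benzyloxy)phenol
Product: 13 2-allyl-3,5-bis(benzyloxy)-6-(ArD-methyl)phenol, via 4-ArD-2-phenyl-4H-1,3,2-benzodioxaborin 12 (not isolated)
Conditions: PhB(OH)2, EtCO2H (cat.), toluene, reflux (Dean–Stark); evaporate; Et3SiH, CF3CO2H, CH2Cl2, −20 to 0 °C; aq. work-up
Reagents that add atoms: none
Why: Boron-templated ortho-hydroxyalkylation of a phenol by an aldehyde (the aryloxyboronate delivers the aldehyde to the only free ortho carbon, the future C8, and the adduct is held as the cyclic boronate), followed by ionic hydrogenation of the doubly benzylic C–O bond with Et3SiH/CF3CO2H, which should leave the hindered ketone and the allyl group alone.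

Step 8
Reactants: 13 2-allyl-3,5-bis(benzyloxy)-6-(ArD-methyl)phenol
Product: 14 [2-allyl-3,5-bis(benzyloxy)-6-(ArD-methyl)phenoxy]triisopropylsilane
Conditions: i-Pr3SiOTf, 2,6-lutidine, CH2Cl2, 0 °C to rt
Reagents that add atoms: triisopropylsilyl trifluoromethanesulfonate, CC(C)[Si](OS(=O)(=O)C(F)(F)F)(C(C)C)C(C)C
Why: Silylation of the flanked phenol with the reactive silyl triflate; the triisopropylsilyl ether is chosen because it should survive the carbonate/methanol of step 10 yet fall to fluoride in step 15.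

Step 9
Reactants: 14 [2-allyl-3,5-bis(benzyloxy)-6-(ArD-methyl)phenoxy]triisopropylsilane
Product: 16 2-[2,4-bis(benzyloxy)-5-(ArD-methyl)-6-(triisopropylsilyloxy)phenyl]acetaldehyde, via 1,2-diol 15 (not isolated)
Conditions: OsO4 (2 mol %), NaIO4, 2,6-lutidine, dioxane/H2O, rt
Reagents that add atoms: sodium periodate, [Na+].[O-]I(=O)(=O)=O (terminal oxygen source, relayed through catalytic osmium tetroxide, O=[Os](=O)(=O)=O)
Why: Lemieux–Johnson oxidative cleavage (osmylation of the terminal alkene, then periodate cleavage of the diol), buffered with 2,6-lutidine; the electron-rich aryl ethers and the benzylic CH2 bridge should not be attacked.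

Step 10
Reactants: 16 2-[2,4-bis(benzyloxy)-5-(ArD-methyl)-6-(triisopropylsilyloxy)phenyl]acetaldehyde
Product: 17 [3,5-bis(benzyloxy)-6-(ArD-methyl)-2-(prop-2-yn-1-yl)phenoxy]triisopropylsilane
Conditions: dimethyl (1-diazo-2-oxopropyl)phosphonate, K2CO3, MeOH/THF, 0 °C to rt
Reagents that add atoms: dimethyl (1-diazo-2-oxopropyl)phosphonate, COP(=O)(OC)C(=[N+]=[N-])C(C)=O
Why: Seyferth–Gilbert homologation in its Ohira–Bestmann form, whose mild carbonate base tolerates the enolisable arylacetaldehyde and, at low temperature and short contact time, should not isomerise the propargyl arene to the allene.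

Step 11
Reactants: 18 4-bromocatechol
Product: 19 dibenzyl 4-bromo-1,2-phenylene dicarbonate
Conditions: benzyl chloroformate (2.3 equiv), Et3N, CH2Cl2, −10 to 0 °C
Reagents that add atoms: benzyl chloroformate, O=C(Cl)OCc1ccccc1
Why: O-acylation of both phenols by the chloroformate under amine base; the two benzyl carbonates make ring B electron-poor for steps 12–16 and are cleaved in the final hydrogenolysis.

Step 12
Reactants: 17 [3,5-bis(benzyloxy)-6-(ArD-methyl)-2-(prop-2-yn-1-yl)phenoxy]triisopropylsilane; 19 dibenzyl 4-bromo-1,2-phenylene dicarbonate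
Product: 20 [3,5-bis(benzyloxy)-6-(ArD-methyl)-2-{3-[3,4-bis(benzyloxycarbonyloxy)phenyl]prop-2-yn-1-yl}phenoxy]triisopropylsilane
Conditions: Pd(PPh3)4 (5 mol %), CuI (5 mol %), Et3N, THF, 50 °C
Reagents that add atoms: none
Why: Sonogashira coupling of the terminal alkyne with an aryl bromide that is activated toward oxidative addition by its two acyloxy substituents; the tertiary amine base should spare the carbonates.

Step 13
Reactants: 20 [3,5-bis(benzyloxy)-6-(ArD-methyl)-2-{3-[3,4-bis(benzyloxycarbonyloxy)phenyl]prop-2-yn-1-yl}phenoxy]triisopropylsilane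
Product: 21 [3,5-bis(benzyloxy)-6-(ArD-methyl)-2-{(2Z)-3-[3,4-bis(benzyloxycarbonyloxy)phenyl]prop-2-en-1-yl}phenoxy]triisopropylsilane
Conditions: H2 (1 atm), Pd/CaCO3 poisoned with Pb(OAc)2, quinoline, EtOAc, rt
Reagents that add atoms: none
Why: Lindlar semihydrogenation, syn delivery of one equivalent of H2 on the lead-poisoned Pd/CaCO3 surface giving the Z-alkene; benzyl ethers and benzyl carbonates should not be cleaved by this catalyst.

Step 14
Reactants: 21 [3,5-bis(benzyloxy)-6-(ArD-methyl)-2-{(2Z)-3-[3,4-bis(benzyloxycarbonyloxy)phenyl]prop-2-en-1-yl}phenoxy]triisopropylsilane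
Product: 22 (2S,3R)-2-[3,4-bis(benzyloxycarbonyloxy)phenyl]-3-{[2,4-bis(benzyloxy)-5-(ArD-methyl)-6-(triisopropylsilyloxy)phenyl]methyl}oxirane (cis-epoxide)
Conditions: (S,S)-Mn(salen)Cl (5 mol %), mCPBA, N-methylmorpholine N-oxide, CH2Cl2, −78 °C
Reagents that add atoms: 3-chloroperoxybenzoic acid, OOC(=O)c1cccc(Cl)c1
Why: Jacobsen–Katsuki epoxidation of an aryl-conjugated Z-alkene; the (S,S)-catalyst transfers oxygen to the face that makes the benzylic carbon S (the sense known for indene and cis-β-methylstyrene), so the cis-epoxide is (2S,3R), and the low temperature should disfavour stepwise collapse to the trans-epoxide.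

Step 15
Reactants: 22 (2S,3R)-2-[3,4-bis(benzyloxycarbonyloxy)phenyl]-3-{[2,4-bis(benzyloxy)-5-(ArD-methyl)-6-(triisopropylsilyloxy)phenyl]methyl}oxirane
Product: 23 (2S,3R)-2-[3,4-bis(benzyloxycarbonyloxy)phenyl]-3-{[2,4-bis(benzyloxy)-6-hydroxy-5-(ArD-methyl)phenyl]methyl}oxirane
Conditions: Bu4NF, AcOH (1:1), THF, 0 °C to rt
Reagents that add atoms: none
Why: Fluoride-induced cleavage of the aryl silyl ether, buffered with acetic acid so that no free phenoxide is present to attack C3 or the carbonate groups.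

Step 16
Reactants: 23 (2S,3R)-2-[3,4-bis(benzyloxycarbonyloxy)phenyl]-3-{[2,4-bis(benzyloxy)-6-hydroxy-5-(ArD-methyl)phenyl]methyl}oxirane
Product: 24 (2R,3R)-5,7-bis(benzyloxy)-2-[3,4-bis(benzyloxycarbonyloxy)phenyl]-8-(ArD-methyl)-3,4-dihydro-2H-chromen-3-ol
Conditions: camphor-10-sulfonic acid (0.1 equiv), CH2Cl2, −20 to 0 °C
Reagents that add atoms: none
Why: Protonation (or tight hydrogen bonding) of the oxirane oxygen by the sulfonic acid weakens the benzylic C2–O bond, and the C8a hydroxyl displaces that oxygen from the opposite face through a loose SN2-like transition state; the closest known reaction is the acid-promoted cyclisation of 2-(2,3-epoxy-3-arylpropyl)phenols to flavan-3-ols, established for trans-epoxides. Ring C closes in the 6-endo-tet mode by forming O1–C2, whereas attack at C3 (5-exo, giving a dihydrobenzofuran) is disfavoured because partial positive charge can build up only at the aryl-substituted carbon. C2 is set by inversion of the (2S) oxirane carbon while C3 (R, from step 14) keeps its C–O bond, so the cis-epoxide is translated into the 2,3-cis (2R,3R) arrangement. The step needs clean inversion and endo regioselectivity: the two benzyl carbonate groups withdraw enough electron density from ring B that a free benzylic cation should not form, while the aryl group still polarises the C2–O bond toward the nucleophile. Because the C8a hydroxyl is the only unprotected phenol, no other oxygen can compete, and catalytic acid at low temperature should spare the benzyl ethers and carbonates.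

Step 17
Reactants: 24 (2R,3R)-5,7-bis(benzyloxy)-2-[3,4-bis(benzyloxycarbonyloxy)phenyl]-8-(ArD-methyl)-3,4-dihydro-2H-chromen-3-ol
Product: 25 (2S)-1-[3-{[(2R,3R)-2-(3,4-dihydroxyphenyl)-3,5,7-trihydroxy-3,4-dihydro-2H-chromen-8-yl]methyl}-2,4-dihydroxy-6-methoxy-5-methylphenyl]-2-methylbutan-1-one (target)
Conditions: H2 (1 atm), Pd(OH)2/C, THF/MeOH, rt
Reagents that add atoms: none
Why: Hydrogenolysis of the four benzyl ethers and the two benzyl carbonates (which lose CO2) over Pd(OH)2/C; the flavan C2–O1 bond, the diarylmethane and the chelated aryl ketone should persist at 1 atm, and no stereocentre is touched.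

**Compound list**

1 | (S)-2-methylbutanoic acid | CC[C@H](C)C(=O)O | starting material
2 | 2,4,6-trihydroxytoluene (2-methylbenzene-1,3,5-triol) | Cc1c(O)cc(O)cc1O | starting material
3 | (S)-2-methylbutanoyl chloride | CC[C@H](C)C(=O)Cl | intermediate (not isolated)
4 | (2S)-2-methyl-1-(2,4,6-trihydroxy-3-methylphenyl)butan-1-one | CC[C@H](C)C(=O)c1c(O)cc(O)c(C)c1O | intermediate
5 | (2S)-1-[4,6-bis(benzyloxy)-2-hydroxy-3-methylphenyl]-2-methylbutan-1-one | CC[C@H](C)C(=O)c1c(OCc2ccccc2)cc(OCc2ccccc2)c(C)c1O | intermediate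
6 | (2S)-1-[4,6-bis(benzyloxy)-2-methoxy-3-methylphenyl]-2-methylbutan-1-one | CC[C@H](C)C(=O)c1c(OCc2ccccc2)cc(OCc2ccccc2)c(C)c1OC | intermediate
7 | N-(ArD-methylidene)-N-methylmethanaminium dichlorophosphate (aryl iminium salt) | CC[C@H](C)C(=O)c1c(OCc2ccccc2)c(C=[N+](C)C)c(OCc2ccccc2)c(C)c1OC.[O-]P(Cl)(Cl)=O | intermediate (not isolated)
8 | 2,6-bis(benzyloxy)-4-methoxy-3-methyl-5-[(2S)-2-methylbutanoyl]benzaldehyde (ArD-CHO) | CC[C@H](C)C(=O)c1c(OCc2ccccc2)c(C=O)c(OCc2ccccc2)c(C)c1OC | intermediate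
9 | 3,5-bis(benzyloxy)phenol | Oc1cc(OCc2ccccc2)cc(OCc2ccccc2)c1 | starting material
10 | 1-(allyloxy)-3,5-bis(benzyloxy)benzene | C=CCOc1cc(OCc2ccccc2)cc(OCc2ccccc2)c1 | intermediate
11 | 2-allyl-3,5-bis(benzyloxy)phenol | C=CCc1c(O)cc(OCc2ccccc2)cc1OCc1ccccc1 | intermediate
12 | 8-allyl-4-ArD-5,7-bis(benzyloxy)-2-phenyl-4H-1,3,2-benzodioxaborin (both epimers at its C4) | CC[C@H](C)C(=O)c1c(OCc2ccccc2)c(C2OB(c3ccccc3)Oc3c(CC=C)c(OCc4ccccc4)cc(OCc4ccccc4)c32)c(OCc2ccccc2)c(C)c1OC | intermediate (not isolated)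
13 | 2-allyl-3,5-bis(benzyloxy)-6-(ArD-methyl)phenol (ring A–ring D diarylmethane, free C8a hydroxyl) | CC[C@H](C)C(=O)c1c(OCc2ccccc2)c(Cc2c(OCc3ccccc3)cc(OCc3ccccc3)c(CC=C)c2O)c(OCc2ccccc2)c(C)c1OC | intermediate
14 | [2-allyl-3,5-bis(benzyloxy)-6-(ArD-methyl)phenoxy]triisopropylsilane | CC[C@H](C)C(=O)c1c(OCc2ccccc2)c(Cc2c(OCc3ccccc3)cc(OCc3ccccc3)c(CC=C)c2O[Si](C(C)C)(C(C)C)C(C)C)c(OCc2ccccc2)c(C)c1OC | intermediate
15 | 3-[2,4-bis(benzyloxy)-5-(ArD-methyl)-6-(triisopropylsilyloxy)phenyl]propane-1,2-diol (both epimers at the carbinol carbon) | CC[C@H](C)C(=O)c1c(OCc2ccccc2)c(Cc2c(OCc3ccccc3)cc(OCc3ccccc3)c(CC(O)CO)c2O[Si](C(C)C)(C(C)C)C(C)C)c(OCc2ccccc2)c(C)c1OC | intermediate (not isolated)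
16 | 2-[2,4-bis(benzyloxy)-5-(ArD-methyl)-6-(triisopropylsilyloxy)phenyl]acetaldehyde | CC[C@H](C)C(=O)c1c(OCc2ccccc2)c(Cc2c(OCc3ccccc3)cc(OCc3ccccc3)c(CC=O)c2O[Si](C(C)C)(C(C)C)C(C)C)c(OCc2ccccc2)c(C)c1OC | intermediate
17 | [3,5-bis(benzyloxy)-6-(ArD-methyl)-2-(prop-2-yn-1-yl)phenoxy]triisopropylsilane | CC[C@H](C)C(=O)c1c(OCc2ccccc2)c(Cc2c(OCc3ccccc3)cc(OCc3ccccc3)c(CC#C)c2O[Si](C(C)C)(C(C)C)C(C)C)c(OCc2ccccc2)c(C)c1OC | intermediate
18 | 4-bromocatechol (4-bromobenzene-1,2-diol) | Oc1ccc(Br)cc1O | starting material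
19 | dibenzyl 4-bromo-1,2-phenylene dicarbonate | O=C(OCc1ccccc1)Oc1ccc(Br)cc1OC(=O)OCc1ccccc1 | intermediate
20 | [3,5-bis(benzyloxy)-6-(ArD-methyl)-2-{3-[3,4-bis(benzyloxycarbonyloxy)phenyl]prop-2-yn-1-yl}phenoxy]triisopropylsilane | CC[C@H](C)C(=O)c1c(OCc2ccccc2)c(Cc2c(OCc3ccccc3)cc(OCc3ccccc3)c(CC#Cc3ccc(OC(=O)OCc4ccccc4)c(OC(=O)OCc4ccccc4)c3)c2O[Si](C(C)C)(C(C)C)C(C)C)c(OCc2ccccc2)c(C)c1OC | intermediate
21 | [3,5-bis(benzyloxy)-6-(ArD-methyl)-2-{(2Z)-3-[3,4-bis(benzyloxycarbonyloxy)phenyl]prop-2-en-1-yl}phenoxy]triisopropylsilane | CC[C@H](C)C(=O)c1c(OCc2ccccc2)c(Cc2c(OCc3ccccc3)cc(OCc3ccccc3)c(C/C=C\c3ccc(OC(=O)OCc4ccccc4)c(OC(=O)OCc4ccccc4)c3)c2O[Si](C(C)C)(C(C)C)C(C)C)c(OCc2ccccc2)c(C)c1OC | intermediate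
22 | (2S,3R)-2-[3,4-bis(benzyloxycarbonyloxy)phenyl]-3-{[2,4-bis(benzyloxy)-5-(ArD-methyl)-6-(triisopropylsilyloxy)phenyl]methyl}oxirane (cis) | CC[C@H](C)C(=O)c1c(OCc2ccccc2)c(Cc2c(OCc3ccccc3)cc(OCc3ccccc3)c(C[C@H]3O[C@H]3c3ccc(OC(=O)OCc4ccccc4)c(OC(=O)OCc4ccccc4)c3)c2O[Si](C(C)C)(C(C)C)C(C)C)c(OCc2ccccc2)c(C)c1OC | intermediate
23 | (2S,3R)-2-[3,4-bis(benzyloxycarbonyloxy)phenyl]-3-{[2,4-bis(benzyloxy)-6-hydroxy-5-(ArD-methyl)phenyl]methyl}oxirane (cis, free C8a hydroxyl) | CC[C@H](C)C(=O)c1c(OCc2ccccc2)c(Cc2c(OCc3ccccc3)cc(OCc3ccccc3)c(C[C@H]3O[C@H]3c3ccc(OC(=O)OCc4ccccc4)c(OC(=O)OCc4ccccc4)c3)c2O)c(OCc2ccccc2)c(C)c1OC | intermediate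
24 | (2R,3R)-5,7-bis(benzyloxy)-2-[3,4-bis(benzyloxycarbonyloxy)phenyl]-8-(ArD-methyl)-3,4-dihydro-2H-chromen-3-ol (2,3-cis) | CC[C@H](C)C(=O)c1c(OCc2ccccc2)c(Cc2c(OCc3ccccc3)cc(OCc3ccccc3)c3c2O[C@H](c2ccc(OC(=O)OCc4ccccc4)c(OC(=O)OCc4ccccc4)c2)[C@H](O)C3)c(OCc2ccccc2)c(C)c1OC | intermediate
25 | (2S)-1-[3-{[(2R,3R)-2-(3,4-dihydroxyphenyl)-3,5,7-trihydroxy-3,4-dihydro-2H-chromen-8-yl]methyl}-2,4-dihydroxy-6-methoxy-5-methylphenyl]-2-methylbutan-1-one | CC[C@H](C)C(=O)c1c(O)c(Cc2c(O)cc(O)c3c2O[C@H](c2ccc(O)c(O)c2)[C@H](O)C3)c(O)c(C)c1OC | target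

**Step count and risks**

Total: 17 steps. Longest linear sequence: 14 steps (steps 1–4, 7–10, 12–17).

Steps most likely to fail:

1. Step 16 (ring closure). The opening may drift from backside displacement toward a benzylic cation, which would erode the inversion at C2. Attack may also shift to C3, or a hydride shift may give the benzyl ketone. In that case the C2/C3 relationship would no longer be entrusted to a stereospecific opening. Z-alkene 21 would be epoxidised with (R,R)-Mn(salen)Cl under the conditions of step 14 to the diastereomeric (2R,3S)-cis-epoxide silyl ether F1 and desilylated as in step 15 to the (2R,3S)-epoxy phenol F2. F2 would be closed under deliberately ionising conditions (BF3·OEt2, CH2Cl2, −40 °C), where the C8a oxygen captures the benzylic cation with the usual preference for the 2,3-trans arrangement while C3 (S) is untouched, giving the (2R,3S)-2,3-trans-flavan-3-ol F3; the minor cis isomer would be removed. Dess–Martin oxidation to the (2R)-flavan-3-one F4 and reduction with LiBH(s-Bu)3 in THF at −78 °C, which adds hydride anti to the C2 aryl group, should then return the 2,3-cis alcohol 24.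

2. Step 14 (epoxidation). Oxygen transfer from the Mn(salen)-oxo intermediate may proceed stepwise, letting the benzylic radical rotate and leak to the trans-epoxide, and facial discrimination of an acyclic Z-alkene with a bulky ring A arm may be incomplete. The oxidant class would then be changed rather than the manganese system tuned. Alkene 21 would be treated with 30% aqueous H2O2 and a catalyst formed from Ti(OiPr)4 and the appropriate enantiomer of a chiral salan ligand (CH2Cl2, rt). This is a concerted peroxo-titanium oxygen transfer, known to be stereospecific for aryl-conjugated Z-alkenes, and should lead back to 22. No compound outside the list is made (F0).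

3. Step 7 (union of rings A and D). The hexasubstituted, electron-rich aldehyde 8 may fail to add within the boronate template, or the ketone may be touched during the ionic hydrogenation. The C–H bond would then be made first and the C–C bond second. NaBH4 (THF/MeOH, 0 °C) should reduce only the aldehyde of 8 to the benzylic alcohol (2S)-1-[2,4-bis(benzyloxy)-3-(hydroxymethyl)-6-methoxy-5-methylphenyl]-2-methylbutan-1-one F5. Its benzylic cation (BF3·OEt2 or H2SO4 on silica, CH2Cl2, −30 °C) would alkylate phenol 11 in a Friedel–Crafts benzylation, expected mainly ortho to the hydroxyl as in cinnamylations of 3,5-dialkoxyphenols, to return to 13. The isomer alkylated between the two benzyloxy groups would have to be separated.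

**Further compounds**

F1 | step 16 | (2R,3S)-2-[3,4-bis(benzyloxycarbonyloxy)phenyl]-3-{[2,4-bis(benzyloxy)-5-(ArD-methyl)-6-(triisopropylsilyloxy)phenyl]methyl}oxirane (cis) | CC[C@H](C)C(=O)c1c(OCc2ccccc2)c(Cc2c(OCc3ccccc3)cc(OCc3ccccc3)c(C[C@@H]3O[C@@H]3c3ccc(OC(=O)OCc4ccccc4)c(OC(=O)OCc4ccccc4)c3)c2O[Si](C(C)C)(C(C)C)C(C)C)c(OCc2ccccc2)c(C)c1OC
F2 | step 16 | (2R,3S)-2-[3,4-bis(benzyloxycarbonyloxy)phenyl]-3-{[2,4-bis(benzyloxy)-6-hydroxy-5-(ArD-methyl)phenyl]methyl}oxirane (cis) | CC[C@H](C)C(=O)c1c(OCc2ccccc2)c(Cc2c(OCc3ccccc3)cc(OCc3ccccc3)c(C[C@@H]3O[C@@H]3c3ccc(OC(=O)OCc4ccccc4)c(OC(=O)OCc4ccccc4)c3)c2O)c(OCc2ccccc2)c(C)c1OC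
F3 | step 16 | (2R,3S)-5,7-bis(benzyloxy)-2-[3,4-bis(benzyloxycarbonyloxy)phenyl]-8-(ArD-methyl)-3,4-dihydro-2H-chromen-3-ol (2,3-trans) | CC[C@H](C)C(=O)c1c(OCc2ccccc2)c(Cc2c(OCc3ccccc3)cc(OCc3ccccc3)c3c2O[C@H](c2ccc(OC(=O)OCc4ccccc4)c(OC(=O)OCc4ccccc4)c2)[C@@H](O)C3)c(OCc2ccccc2)c(C)c1OC
F4 | step 16 | (2R)-5,7-bis(benzyloxy)-2-[3,4-bis(benzyloxycarbonyloxy)phenyl]-8-(ArD-methyl)-2H-chromen-3(4H)-one | CC[C@H](C)C(=O)c1c(OCc2ccccc2)c(Cc2c(OCc3ccccc3)cc(OCc3ccccc3)c3c2O[C@H](c2ccc(OC(=O)OCc4ccccc4)c(OC(=O)OCc4ccccc4)c2)C(=O)C3)c(OCc2ccccc2)c(C)c1OC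
F0 | step 14 | none | none
F5 | step 7 | (2S)-1-[2,4-bis(benzyloxy)-3-(hydroxymethyl)-6-methoxy-5-methylphenyl]-2-methylbutan-1-one | CC[C@H](C)C(=O)c1c(OCc2ccccc2)c(CO)c(OCc2ccccc2)c(C)c1OC
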